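**Retrosynthetic overview**
- The target is cut at the E-alkene: cross-metathesis of a vinyl carbinol (left half, already carrying the cyclohexene ring) with a 6-allyl-1,2-dioxane propanoic acid (right half).
- Left half: the carbinol centre is bought in (R)-linalool. Its vinyl group takes the cyclohexenyl unit (9-BBN, then B-alkyl Suzuki coupling), and its prenyl tail is degraded to the new vinyl group.
- Right half: the 1,2-dioxane is made by [4+2] cycloaddition of singlet oxygen to a (3Z,5E)-diene, then diimide reduction. Diene geometry fixes the C3/C6 relationship; the Roche-ester centre biases the face.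
- The diene comes from Julia–Kocienski olefination of a Roche-ester-derived tetrazolyl sulfone with the lactol of 4-methyl-5,6-dihydro-2H-pyran-2-one, whose ring locks the Z-trisubstituted alkene.
- Rings: the cyclohexene is bought (2,2,6-trimethylcyclohexanone); the dioxane is the only ring formed (step 7).

Assumption: compounds 1, 6, 17 and 20 (20 in high ee) are taken as commercial; 17 is used as the racemate because its stereocentre is destroyed in step 12.

**Route**

Step 1
Reactants: 1 methyl (2S)-3-hydroxy-2-methylpropanoate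
Product: 2 methyl (2S)-3-{[tert-butyl(dimethyl)silyl]oxy}-2-methylpropanoate
Conditions: TBSCl, imidazole, CH2Cl2, 0 °C → rt
Reagents that add atoms: tert-butyldimethylsilyl chloride, CC(C)(C)[Si](C)(C)Cl
Why: Imidazole-promoted silyl ether formation on the primary alcohol; the bought stereocentre is not touched.

Step 2
Reactants: 2 methyl (2S)-3-{[tert-butyl(dimethyl)silyl]oxy}-2-methylpropanoate
Product: 3 (2R)-3-{[tert-butyl(dimethyl)silyl]oxy}-2-methylpropan-1-ol
Conditions: iBu2AlH (2.2 equiv), CH2Cl2, −78 → 0 °C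
Reagents that add atoms: none
Why: Hydride reduction of the ester to the primary alcohol; the descriptor changes only because the priorities change.

Step 3
Reactants: 3 (2R)-3-{[tert-butyl(dimethyl)silyl]oxy}-2-methylpropan-1-ol
Product: 4 5-{[(2S)-3-{[tert-butyl(dimethyl)silyl]oxy}-2-methylpropyl]sulfanyl}-1-phenyl-1H-tetrazole
Conditions: 1-phenyl-1H-tetrazole-5-thiol, PPh3, DIAD, THF, 0 °C → rt
Reagents that add atoms: 1-phenyl-1H-tetrazole-5-thiol, Sc1nnnn1-c1ccccc1
Why: Mitsunobu thioetherification at the primary CH2, so the stereocentre is not involved.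

Step 4
Reactants: 4 5-{[(2S)-3-{[tert-butyl(dimethyl)silyl]oxy}-2-methylpropyl]sulfanyl}-1-phenyl-1H-tetrazole
Product: 5 5-{[(2S)-3-{[tert-butyl(dimethyl)silyl]oxy}-2-methylpropyl]sulfonyl}-1-phenyl-1H-tetrazole
Conditions: H2O2 (30% aq.), (NH4)6Mo7O24·4H2O (cat.), EtOH, 0 °C → rt
Reagents that add atoms: hydrogen peroxide, OO
Why: Molybdate-catalysed sulfide-to-sulfone oxidation gives the Julia–Kocienski reagent; silyl ether and stereocentre are inert.

Step 5
Reactants: 6 4-methyl-5,6-dihydro-2H-pyran-2-one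
Product: 7 4-methyl-5,6-dihydro-2H-pyran-2-ol (anomeric mixture; ring-chain tautomer of (2Z)-5-hydroxy-3-methylpent-2-enal)
Conditions: iBu2AlH (1.05 equiv), CH2Cl2, −78 °C
Reagents that add atoms: none
Why: Partial hydride reduction of the unsaturated δ-lactone to the lactol; the ring holds the trisubstituted alkene in the Z geometry.

Step 6
Reactants: 5 5-{[(2S)-3-{[tert-butyl(dimethyl)silyl]oxy}-2-methylpropyl]sulfonyl}-1-phenyl-1H-tetrazole + 7 4-methyl-5,6-dihydro-2H-pyran-2-ol
Product: 9 (3Z,5E,7R)-8-{[tert-butyl(dimethyl)silyl]oxy}-3,7-dimethylocta-3,5-dien-1-ol, via potassium α-sulfonyl carbanion 8 (not isolated)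
Conditions: 5 (1.3 equiv), KN(SiMe3)2 (2.4 equiv), DME, −60 °C; then 7, −60 °C → rt
Reagents that add atoms: none
Why: Julia–Kocienski olefination of the ring-opened hydroxy-enal form of the lactol gives the new disubstituted alkene E-selectively; the Z-trisubstituted alkene comes unchanged from 7 and the Roche centre is untouched.

Step 7
Reactants: 9 (3Z,5E,7R)-8-{[tert-butyl(dimethyl)silyl]oxy}-3,7-dimethylocta-3,5-dien-1-ol
Product: 10 2-[(3R,6S)-6-[(2S)-1-{[tert-butyl(dimethyl)silyl]oxy}propan-2-yl]-3-methyl-3,6-dihydro-1,2-dioxin-3-yl]ethan-1-ol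
Conditions: O2, tetraphenylporphyrin (cat.), visible light, CH2Cl2, −20 °C
Reagents that add atoms: oxygen, O=O
Why: Suprafacial [4+2] cycloaddition of singlet oxygen (photooxygenation) places the two "outside" groups (the stereogenic side chain on the E terminus, the methyl on the Z terminus) cis on the new ring; the Roche centre directs attack anti to CH2OTBS in the H-eclipsed conformer, a modest bias (about 2–3:1 expected), so the (3S,6R) ring diastereomer and ene by-products are removed by chromatography.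

Step 8
Reactants: 10 2-[(3R,6S)-6-[(2S)-1-{[tert-butyl(dimethyl)silyl]oxy}propan-2-yl]-3-methyl-3,6-dihydro-1,2-dioxin-3-yl]ethan-1-ol
Product: 11 2-[(3S,6S)-6-[(2S)-1-{[tert-butyl(dimethyl)silyl]oxy}propan-2-yl]-3-methyl-1,2-dioxan-3-yl]ethan-1-ol
Conditions: KO2CN=NCO2K, AcOH, MeOH/CH2Cl2, 0 °C → rt
Reagents that add atoms: none
Why: Diimide reduction transfers H2 to the cis ring alkene in a concerted way without cleaving the O–O bond; no stereocentre is touched (the C3 descriptor changes by priority only).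

Step 9
Reactants: 11 2-[(3S,6S)-6-[(2S)-1-{[tert-butyl(dimethyl)silyl]oxy}propan-2-yl]-3-methyl-1,2-dioxan-3-yl]ethan-1-ol
Product: 12 2-[(3S,6S)-6-[(2S)-1-{[tert-butyl(dimethyl)silyl]oxy}propan-2-yl]-3-methyl-1,2-dioxan-3-yl]acetaldehyde
Conditions: Dess–Martin periodinane, NaHCO3, CH2Cl2, 0 °C → rt
Reagents that add atoms: none
Why: Dess–Martin oxidation under buffered, non-basic conditions that leave the dialkyl peroxide and the silyl ether intact.

Step 10
Reactants: 12 2-[(3S,6S)-6-[(2S)-1-{[tert-butyl(dimethyl)silyl]oxy}propan-2-yl]-3-methyl-1,2-dioxan-3-yl]acetaldehyde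
Product: 13 tert-butyl(dimethyl){(2S)-2-[(3S,6S)-6-methyl-6-(prop-2-en-1-yl)-1,2-dioxan-3-yl]propoxy}silane
Conditions: Ph3PCH3Br, KN(SiMe3)2, THF, 0 °C; then 12, −78 → 0 °C
Reagents that add atoms: methyltriphenylphosphonium bromide, C[P+](c1ccccc1)(c1ccccc1)c1ccccc1.[Br-]
Why: Wittig methylenation; addition of the ylide to the unhindered aldehyde at low temperature should outrun enolisation, so the β-peroxy aldehyde should not ring-open by retro-oxa-Michael elimination.

Step 11
Reactants: 13 tert-butyl(dimethyl){(2S)-2-[(3S,6S)-6-methyl-6-(prop-2-en-1-yl)-1,2-dioxan-3-yl]propoxy}silane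
Product: 16 (2R)-2-[(3S,6S)-6-methyl-6-(prop-2-en-1-yl)-1,2-dioxan-3-yl]propanoic acid, via primary alcohol 14 (not isolated), via aldehyde 15 (not isolated)
Conditions: CrO3, H2SO4, H2O, acetone, 0 °C
Reagents that add atoms: water, O
Why: Jones oxidation: the acidic medium cleaves the primary silyl ether and the alcohol is oxidised through the aldehyde hydrate to the acid; peroxide and terminal alkene survive, and the short cold acidic exposure should not epimerise the α-centre.

Step 12
Reactants: 17 2,2,6-trimethylcyclohexanone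
Product: 19 2,6,6-trimethylcyclohex-1-en-1-yl trifluoromethanesulfonate, via lithium enolate 18 (not isolated)
Conditions: LiN(iPr)2, THF, −78 → 0 °C; then PhNTf2, 0 °C → rt
Reagents that add atoms: N-phenylbis(trifluoromethanesulfonimide), O=S(=O)(N(c1ccccc1)S(=O)(=O)C(F)(F)F)C(F)(F)F
Why: Deprotonation at the only enolisable position and O-triflation of the enolate (enol triflate formation) gives the tetrasubstituted alkenyl triflate.

Step 13
Reactants: 20 (3R)-3,7-dimethylocta-1,6-dien-3-ol [(R)-linalool] + 19 2,6,6-trimethylcyclohex-1-en-1-yl trifluoromethanesulfonate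
Product: 22 (3R)-3,7-dimethyl-1-(2,6,6-trimethylcyclohex-1-en-1-yl)oct-6-en-3-ol, via B-alkyl-9-BBN adduct 21 (not isolated)
Conditions: 9-BBN, THF, 0 °C → rt; then 19, PdCl2(dppf)·CH2Cl2 (5 mol%), AsPh3, Cs2CO3, DMF/H2O, 60 °C
Reagents that add atoms: none
Why: Chemoselective anti-Markovnikov hydroboration of the monosubstituted vinyl group, then B-alkyl Suzuki–Miyaura coupling with the alkenyl triflate; the bought carbinol centre is not involved.

Step 14
Reactants: 22 (3R)-3,7-dimethyl-1-(2,6,6-trimethylcyclohex-1-en-1-yl)oct-6-en-3-ol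
Product: 24 (5S)-5-methyl-5-[2-(2,6,6-trimethylcyclohex-1-en-1-yl)ethyl]oxolan-2-ol (anomeric mixture), via vicinal diol 23 (not isolated)
Conditions: OsO4 (2 mol%), NaIO4, 2,6-lutidine, dioxane/H2O, rt
Reagents that add atoms: NaIO4 (oxygen relayed through catalytic OsO4), [Na+].[O-]I(=O)(=O)=O
Why: Lemieux–Johnson oxidation: OsO4 dihydroxylates the accessible trisubstituted alkene much faster than the hindered tetrasubstituted ring alkene, NaIO4 cleaves the diol, and the hydroxy aldehyde closes to the lactol.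

Step 15
Reactants: 24 (5S)-5-methyl-5-[2-(2,6,6-trimethylcyclohex-1-en-1-yl)ethyl]oxolan-2-ol
Product: 27 (3S)-3-methyl-5-(2,6,6-trimethylcyclohex-1-en-1-yl)pent-1-en-3-ol, via hydroperoxy oxolane 25 (not isolated), via tertiary formate 26 (not isolated)
Conditions: H2O2 (50% aq.), H2SO4 (cat.), Et2O, 0 °C, aqueous wash; then FeSO4·7H2O, Cu(OAc)2·H2O, MeOH, −20 °C → rt; then K2CO3, MeOH, rt
Reagents that add atoms: none
Why: Acid-catalysed exchange of the lactol OH for OOH, then Schreiber-type fragmentation: the anomeric alkoxy radical undergoes β-scission, Cu(OAc)2 oxidises the primary radical to the terminal alkene, and the tertiary formate is methanolysed; no bond to the carbinol centre is broken.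

Step 16
Reactants: 16 (2R)-2-[(3S,6S)-6-methyl-6-(prop-2-en-1-yl)-1,2-dioxan-3-yl]propanoic acid + 27 (3S)-3-methyl-5-(2,6,6-trimethylcyclohex-1-en-1-yl)pent-1-en-3-ol
Product: 28 (2R)-2-[(3S,6S)-6-[(2E,4S)-4-hydroxy-4-methyl-6-(2,6,6-trimethylcyclohex-1-en-1-yl)hex-2-en-1-yl]-6-methyl-1,2-dioxan-3-yl]propanoic acid
Conditions: second-generation Hoveyda–Grubbs catalyst RuCl2(H2IMes)(=CH-C6H4-2-OiPr) (5 mol%), 27 (3 equiv), CH2Cl2, 40 °C
Reagents that add atoms: none
Why: Olefin cross-metathesis between the unhindered allyl group and the slowly homodimerising tertiary allylic alcohol gives the E-alkene under thermodynamic control; the ruthenium carbene tolerates peroxide, free acid and tertiary alcohol, and no stereocentre is touched.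

**Compound list**

1 | methyl (2S)-3-hydroxy-2-methylpropanoate | COC(=O)[C@@H](C)CO | starting material
2 | methyl (2S)-3-{[tert-butyl(dimethyl)silyl]oxy}-2-methylpropanoate | COC(=O)[C@@H](C)CO[Si](C)(C)C(C)(C)C | intermediate
3 | (2R)-3-{[tert-butyl(dimethyl)silyl]oxy}-2-methylpropan-1-ol | OC[C@@H](C)CO[Si](C)(C)C(C)(C)C | intermediate
4 | 5-{[(2S)-3-{[tert-butyl(dimethyl)silyl]oxy}-2-methylpropyl]sulfanyl}-1-phenyl-1H-tetrazole | c1ccccc1-n1nnnc1SC[C@@H](C)CO[Si](C)(C)C(C)(C)C | intermediate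
5 | 5-{[(2S)-3-{[tert-butyl(dimethyl)silyl]oxy}-2-methylpropyl]sulfonyl}-1-phenyl-1H-tetrazole | c1ccccc1-n1nnnc1S(=O)(=O)C[C@@H](C)CO[Si](C)(C)C(C)(C)C | intermediate
6 | 4-methyl-5,6-dihydro-2H-pyran-2-one | CC1=CC(=O)OCC1 | starting material
7 | 4-methyl-5,6-dihydro-2H-pyran-2-ol (anomeric mixture) | CC1=CC(O)OCC1 | intermediate
8 | potassium salt of the α-sulfonyl carbanion of 5 | [K+].c1ccccc1-n1nnnc1S(=O)(=O)[CH-][C@@H](C)CO[Si](C)(C)C(C)(C)C | intermediate (not isolated)
9 | (3Z,5E,7R)-8-{[tert-butyl(dimethyl)silyl]oxy}-3,7-dimethylocta-3,5-dien-1-ol | OCC/C(C)=C\C=C\[C@@H](C)CO[Si](C)(C)C(C)(C)C | intermediate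
10 | 2-[(3R,6S)-6-[(2S)-1-{[tert-butyl(dimethyl)silyl]oxy}propan-2-yl]-3-methyl-3,6-dihydro-1,2-dioxin-3-yl]ethan-1-ol | OCC[C@]1(C)C=C[C@@H]([C@@H](C)CO[Si](C)(C)C(C)(C)C)OO1 | intermediate
11 | 2-[(3S,6S)-6-[(2S)-1-{[tert-butyl(dimethyl)silyl]oxy}propan-2-yl]-3-methyl-1,2-dioxan-3-yl]ethan-1-ol | OCC[C@]1(C)CC[C@@H]([C@@H](C)CO[Si](C)(C)C(C)(C)C)OO1 | intermediate
12 | 2-[(3S,6S)-6-[(2S)-1-{[tert-butyl(dimethyl)silyl]oxy}propan-2-yl]-3-methyl-1,2-dioxan-3-yl]acetaldehyde | O=CC[C@]1(C)CC[C@@H]([C@@H](C)CO[Si](C)(C)C(C)(C)C)OO1 | intermediate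
13 | tert-butyl(dimethyl){(2S)-2-[(3S,6S)-6-methyl-6-(prop-2-en-1-yl)-1,2-dioxan-3-yl]propoxy}silane | C=CC[C@]1(C)CC[C@@H]([C@@H](C)CO[Si](C)(C)C(C)(C)C)OO1 | intermediate
14 | (2S)-2-[(3S,6S)-6-methyl-6-(prop-2-en-1-yl)-1,2-dioxan-3-yl]propan-1-ol | C=CC[C@]1(C)CC[C@@H]([C@@H](C)CO)OO1 | intermediate (not isolated)
15 | (2R)-2-[(3S,6S)-6-methyl-6-(prop-2-en-1-yl)-1,2-dioxan-3-yl]propanal | C=CC[C@]1(C)CC[C@@H]([C@@H](C)C=O)OO1 | intermediate (not isolated)
16 | (2R)-2-[(3S,6S)-6-methyl-6-(prop-2-en-1-yl)-1,2-dioxan-3-yl]propanoic acid | C=CC[C@]1(C)CC[C@@H]([C@@H](C)C(=O)O)OO1 | intermediate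
17 | 2,2,6-trimethylcyclohexanone (racemic) | CC1CCCC(C)(C)C1=O | starting material
18 | lithium 2,6,6-trimethylcyclohex-1-en-1-olate | [Li+].[O-]C1=C(C)CCCC1(C)C | intermediate (not isolated)
19 | 2,6,6-trimethylcyclohex-1-en-1-yl trifluoromethanesulfonate | CC1=C(OS(=O)(=O)C(F)(F)F)C(C)(C)CCC1 | intermediate
20 | (3R)-3,7-dimethylocta-1,6-dien-3-ol [(R)-(−)-linalool] | C=C[C@](C)(O)CCC=C(C)C | starting material
21 | (3S)-1-(9-borabicyclo[3.3.1]nonan-9-yl)-3,7-dimethyloct-6-en-3-ol | CC(C)=CCC[C@@](C)(O)CCB1C2CCCC1CCC2 | intermediate (not isolated)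
22 | (3R)-3,7-dimethyl-1-(2,6,6-trimethylcyclohex-1-en-1-yl)oct-6-en-3-ol | CC1=C(CC[C@](C)(O)CCC=C(C)C)C(C)(C)CCC1 | intermediate
23 | (6S)-2,6-dimethyl-8-(2,6,6-trimethylcyclohex-1-en-1-yl)octane-2,3,6-triol (both C3 epimers) | CC1=C(CC[C@](C)(O)CCC(O)C(C)(C)O)C(C)(C)CCC1 | intermediate (not isolated)
24 | (5S)-5-methyl-5-[2-(2,6,6-trimethylcyclohex-1-en-1-yl)ethyl]oxolan-2-ol (anomeric mixture) | CC1=C(CC[C@@]2(C)CCC(O)O2)C(C)(C)CCC1 | intermediate
25 | (2S)-5-hydroperoxy-2-methyl-2-[2-(2,6,6-trimethylcyclohex-1-en-1-yl)ethyl]oxolane | CC1=C(CC[C@@]2(C)CCC(OO)O2)C(C)(C)CCC1 | intermediate (not isolated)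
26 | (3S)-3-methyl-5-(2,6,6-trimethylcyclohex-1-en-1-yl)pent-1-en-3-yl formate | C=C[C@@](C)(OC=O)CCC1=C(C)CCCC1(C)C | intermediate (not isolated)
27 | (3S)-3-methyl-5-(2,6,6-trimethylcyclohex-1-en-1-yl)pent-1-en-3-ol | C=C[C@@](C)(O)CCC1=C(C)CCCC1(C)C | intermediate
28 | (2R)-2-[(3S,6S)-6-[(2E,4S)-4-hydroxy-4-methyl-6-(2,6,6-trimethylcyclohex-1-en-1-yl)hex-2-en-1-yl]-6-methyl-1,2-dioxan-3-yl]propanoic acid | CC1=C(CC[C@](C)(O)/C=C/C[C@]2(C)CC[C@@H]([C@@H](C)C(=O)O)OO2)C(C)(C)CCC1 | target

**Totals**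
Total step count: 16.
Longest linear sequence: 11 steps (steps 1–4, 6–11 and 16).

**Three steps most likely to fail**

Step 7 (cycloaddition). The diene terminus that becomes the quaternary carbon carries an "inside" CH2 group, so the ene reaction of singlet oxygen can compete, the addition may lose stereospecificity, and the facial bias from the Roche centre is only modest. Fallback: set out from 9 and come back at 10 by replacing the photochemical singlet-oxygen reaction with a ground-state-oxygen radical-cation chain oxygenation (Barton–Haynes type: (4-BrC6H4)3N SbCl6 (5 mol%), O2, CH2Cl2, −78 °C). Here O2 adds to the diene radical cation and the ring then closes, so the ene channel is not open; the C3/C6 ratio would have to be checked because this path is stepwise. No new compound lies on the way.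

Step 6 (Julia–Kocienski reaction of a lactol). The lactol may react sluggishly, the E-selectivity with an enal can be lower, and the Z-enal can isomerise under base. Fallback: exchange the roles of the partners and use a Wittig reaction of an allylic ylide; it sets out from 2 and 6 and comes back at 9. Ester 2 is reduced (iBu2AlH, CH2Cl2, −78 °C) to (2S)-3-{[tert-butyl(dimethyl)silyl]oxy}-2-methylpropanal F1. Lactone 6 is reduced (iBu2AlH, 3 equiv, CH2Cl2, −78 → 0 °C) to (2Z)-3-methylpent-2-ene-1,5-diol F2. Its allylic hydroxyl is replaced selectively by chloride (N-chlorosuccinimide, Me2S, CH2Cl2, −20 → 0 °C) to give (3Z)-5-chloro-3-methylpent-3-en-1-ol F3. PBu3 (MeCN, 60 °C) gives tributyl[(2Z)-5-hydroxy-3-methylpent-2-en-1-yl]phosphonium chloride F4. Treatment with KOtBu (2 equiv, THF, −78 °C) and then F1 gives 9, with the E-selectivity usual for allylic trialkylphosphonium ylides.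

Step 15 (perhydrolysis and FeSO4/Cu(OAc)2 fragmentation). Hydroperoxide exchange may be incomplete, and the alkoxy radical can be diverted to the lactone. Fallback: set out from 24 and come back at 27 by rhodium-catalysed transfer hydroformylation ([Rh(cod)(OMe)]2 (2 mol%), Xantphos, 3-MeOC6H4CO2H (cat.), norbornadiene, THF, 60 °C). This removes the formyl group of the open hydroxy-aldehyde form of 24 onto norbornadiene and leaves the terminal alkene directly; only one β-hydrogen position exists, so only the vinyl carbinol can form. No new compound lies on the way.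

**Further compounds**
F1 | step 6 | (2S)-3-{[tert-butyl(dimethyl)silyl]oxy}-2-methylpropanal | O=C[C@@H](C)CO[Si](C)(C)C(C)(C)C
F2 | step 6 | (2Z)-3-methylpent-2-ene-1,5-diol | OC/C=C(C)\CCO
F3 | step 6 | (3Z)-5-chloro-3-methylpent-3-en-1-ol | ClC/C=C(C)\CCO
F4 | step 6 | tributyl[(2Z)-5-hydroxy-3-methylpent-2-en-1-yl]phosphonium chloride | CCCC[P+](CCCC)(CCCC)C/C=C(C)\CCO.[Cl-]
F0 | step 7 | none | none
F0 | step 15 | none | none
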